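## Retrosynthetic overview

1. Target 18 ⇐ acid: ene-dione 16 loses MeOH, ring B (pyran) closes by oxa-6π (C-1–O-2 bond), and the MOM and tert-butyl groups fall off.
2. 16 ⇐ light: intramolecular alkyne de Mayo reaction of the acyclic 1,3-diketone 14 forms C-8a–C-4a and C-3–C-4, so ring A (carbocycle) is made first.
3. 14 ⇐ C-methoxymethylation of diketone 12 ⇐ crossed Claisen of Weinreb amide 10 with tert-butyl levulinate 11.
4. 10 ⇐ esterification of hydroxy amide 5 with MOM-protected orsellinic acid 8 (from 6).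
5. 5 ⇐ Fráter–Seebach methylation (C-7 set by C-6) ⇐ alkynylation of the epoxide from ethyl (S)-4-chloro-3-hydroxybutanoate 1 (source of C-6).

Assumption: 1, 6 and 11 are purchased; ring positions use 1H-isochromene numbering (C-1 = OCH2, O-2, C-3 carries the propanoic acid chain, ring A = C-4a, C-5 to C-8, C-8a); ArCO = 2,4-bis(methoxymethoxy)-6-methylbenzoyl.

## Route

Step 1
Reactants: 1 ethyl (3S)-4-chloro-3-hydroxybutanoate
Product: 2 ethyl 2-[(2S)-oxiran-2-yl]acetate
Conditions: Ag2O, DME, 60 °C, dark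
Reagents that add atoms: none
Why: Intramolecular Williamson etherification at C-4 leaves the C-3 stereocentre untouched, and the non-basic silver conditions avoid E1cB opening of the β,γ-epoxy ester to the 4-hydroxycrotonate.

Step 2
Reactants: 2 ethyl 2-[(2S)-oxiran-2-yl]acetate
Product: 3 ethyl (3R)-3-hydroxyhex-5-ynoate
Conditions: HC≡CH, n-BuLi, THF, −78 °C; BF3·OEt2; then 2, −78 °C; aq. NH4Cl
Reagents that add atoms: lithium acetylide (made in the flask from acetylene), [Li+].[C-]#C
Why: Yamaguchi–Hirao alkynylation, in which the BF3-activated epoxide is opened at its terminal carbon faster than the ester is attacked, so the purchased centre is kept (the descriptor changes only through priorities).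

Step 3
Reactants: 3 ethyl (3R)-3-hydroxyhex-5-ynoate
Product: 4 ethyl (2R,3R)-3-hydroxy-2-methylhex-5-ynoate
Conditions: LiN(iPr)2 (3.2 equiv), THF, −78 → −20 °C; MeI (1.2 equiv), −78 → −20 °C; aq. NH4Cl
Reagents that add atoms: iodomethane, CI
Why: Fráter–Seebach alkylation, in which the chelated lithium alkoxide–enolate is methylated anti to the C-3 side chain so the purchased carbinol centre sets the new (2R) methyl centre (typically ≥10:1), while the third equivalent of base only parks on the alkyne C–H, whose acetylide is inert to MeI at this temperature.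

Step 4
Reactants: 4 ethyl (2R,3R)-3-hydroxy-2-methylhex-5-ynoate
Product: 5 (2R,3R)-3-hydroxy-N-methoxy-N,2-dimethylhex-5-ynamide
Conditions: MeNH(OMe)·HCl, AlMe3, CH2Cl2, 0 °C → rt
Reagents that add atoms: N,O-dimethylhydroxylamine hydrochloride, CNOC.Cl
Why: Weinreb amidation through the aluminium amide converts the ester without epimerising or dehydrating the anti-aldol unit.

Step 5
Reactants: 6 orsellinic acid (2,4-dihydroxy-6-methylbenzoic acid)
Product: 8 2,4-bis(methoxymethoxy)-6-methylbenzoic acid, via tris-MOM ester 7 (not isolated)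
Conditions: NaH, MOMCl, DMF, 0 °C → rt; then LiOH, THF/H2O, rt; dil. HCl to pH 4, 0 °C
Reagents that add atoms: chloromethyl methyl ether, COCCl; lithium hydroxide, [Li+].[OH-]
Why: Exhaustive Williamson O-alkylation followed by saponification cleaves only the activated acetal-type MOM ester, because the two aryl MOM ethers are stable to base.

Step 6
Reactants: 8 2,4-bis(methoxymethoxy)-6-methylbenzoic acid; 5 (2R,3R)-3-hydroxy-N-methoxy-N,2-dimethylhex-5-ynamide
Product: 10 (2R,3R)-1-[methoxy(methyl)amino]-2-methyl-1-oxohex-5-yn-3-yl 2,4-bis(methoxymethoxy)-6-methylbenzoate, via acyl fluoride 9 (not isolated)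
Conditions: 8, cyanuric fluoride, pyridine, CH2Cl2, −10 °C → rt; then 5, NaN(SiMe3)2, THF, −78 → 0 °C
Reagents that add atoms: none
Why: Acyl fluoride esterification, in which the di-ortho-substituted acid is activated without chloride (so the ortho MOM ether is not lost through benzodioxinone formation) and acylates the sodium alkoxide of 5 with retention at the carbinol carbon.

Step 7
Reactants: 10 (2R,3R)-1-[methoxy(methyl)amino]-2-methyl-1-oxohex-5-yn-3-yl 2,4-bis(methoxymethoxy)-6-methylbenzoate; 11 tert-butyl 4-oxopentanoate (tert-butyl levulinate)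
Product: 12 tert-butyl (7R,8R)-8-{[2,4-bis(methoxymethoxy)-6-methylbenzoyl]oxy}-7-methyl-4,6-dioxoundec-10-ynoate
Conditions: 11 (2.6 equiv), LiN(iPr)2 (2.5 equiv), THF, −78 °C; then 10, −78 → −10 °C; aq. NH4Cl
Reagents that add atoms: none
Why: Crossed Claisen condensation, in which the kinetic methyl-side enolate of 11 adds to the Weinreb amide, and the enolate is too weak a base to remove the amide α-H or the alkyne C–H, so neither epimerisation nor E1cB loss of the aryl carboxylate occurs and the hindered aryl ester is left alone.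

Step 8
Reactants: 12 tert-butyl (7R,8R)-8-{[2,4-bis(methoxymethoxy)-6-methylbenzoyl]oxy}-7-methyl-4,6-dioxoundec-10-ynoate
Product: 14 tert-butyl (7R,8R)-8-{[2,4-bis(methoxymethoxy)-6-methylbenzoyl]oxy}-5-(methoxymethyl)-7-methyl-4,6-dioxoundec-10-ynoate, via silyl enol ether 13 (not isolated)
Conditions: N,O-bis(trimethylsilyl)acetamide (1.05 equiv), CH2Cl2, rt; then MOMCl (1.2 equiv), ZnBr2 (10 mol %), 0 °C
Reagents that add atoms: chloromethyl methyl ether, COCCl
Why: Mukaiyama-type SN1 alkylation, in which the silyl enol ether attacks the methoxymethyl oxocarbenium ion at carbon (O-alkylation is reversible under ZnBr2), and the new C-5 centre is formed as a mixture that does not matter because this carbon becomes sp2.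

Step 9
Reactants: 14 tert-butyl (7R,8R)-8-{[2,4-bis(methoxymethoxy)-6-methylbenzoyl]oxy}-5-(methoxymethyl)-7-methyl-4,6-dioxoundec-10-ynoate
Product: 18 3-[(6R,7R)-6-[(2,4-dihydroxy-6-methylbenzoyl)oxy]-7-methyl-8-oxo-5,6,7,8-tetrahydro-1H-isochromen-3-yl]propanoic acid, via cyclobutenol photoadduct 15 (not isolated), via ene-dione 16 (not isolated), via MOM-protected isochromenone 17 (not isolated)
Conditions: hν (300 nm, Pyrex), degassed cyclohexane/EtOAc, 5 mM, 15 °C; evaporate; then TFA/CH2Cl2/H2O (25:73:2), 0 °C → rt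
Reagents that add atoms: none
Why: Proposed new method: direct excitation of the chelated enol of the 2-substituted 1,3-diketone lets its C=C add to the tethered terminal alkyne in the only strain-free mode (central carbon to the internal alkyne carbon, closing six-membered ring A, and enol carbinol carbon to the terminal CH), the strained cyclobutenol 15 then undergoes spontaneous retro-aldol cleavage to the Z-ene-dione 16 (net insertion of the alkyne into the C–acyl bond), and acid ionises the methoxymethyl group through the dienol so that the resulting 1-oxatriene closes by oxa-6π electrocyclisation to ring B while the same acid removes the MOM and tert-butyl groups, the two stereocentres being untouched because no base is present; the closest known reactions are the de Mayo reaction of enolised 1,3-diketones with alkenes and intramolecular enone–alkyne [2+2] photocycloadditions, but an intramolecular alkyne de Mayo cascade on an acyclic 2-substituted diketone leading to a 1H-isochromen-8-one has not been described.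

## Compound list

1 | ethyl (3S)-4-chloro-3-hydroxybutanoate | ClC[C@@H](O)CC(=O)OCC | starting material
2 | ethyl 2-[(2S)-oxiran-2-yl]acetate | C1[C@@H](O1)CC(=O)OCC | intermediate
3 | ethyl (3R)-3-hydroxyhex-5-ynoate | C#CC[C@@H](O)CC(=O)OCC | intermediate
4 | ethyl (2R,3R)-3-hydroxy-2-methylhex-5-ynoate | C#CC[C@@H](O)[C@@H](C)C(=O)OCC | intermediate
5 | (2R,3R)-3-hydroxy-N-methoxy-N,2-dimethylhex-5-ynamide | C#CC[C@@H](O)[C@@H](C)C(=O)N(C)OC | intermediate
6 | orsellinic acid (2,4-dihydroxy-6-methylbenzoic acid) | Cc1cc(O)cc(O)c1C(=O)O | starting material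
7 | methoxymethyl 2,4-bis(methoxymethoxy)-6-methylbenzoate (not isolated) | Cc1cc(OCOC)cc(OCOC)c1C(=O)OCOC | intermediate
8 | 2,4-bis(methoxymethoxy)-6-methylbenzoic acid | Cc1cc(OCOC)cc(OCOC)c1C(=O)O | intermediate
9 | 2,4-bis(methoxymethoxy)-6-methylbenzoyl fluoride (not isolated) | Cc1cc(OCOC)cc(OCOC)c1C(F)=O | intermediate
10 | (2R,3R)-1-[methoxy(methyl)amino]-2-methyl-1-oxohex-5-yn-3-yl 2,4-bis(methoxymethoxy)-6-methylbenzoate | C#CC[C@@H](OC(=O)c1c(C)cc(OCOC)cc1OCOC)[C@@H](C)C(=O)N(C)OC | intermediate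
11 | tert-butyl 4-oxopentanoate (tert-butyl levulinate) | CC(=O)CCC(=O)OC(C)(C)C | starting material
12 | tert-butyl (7R,8R)-8-(ArCO2)-7-methyl-4,6-dioxoundec-10-ynoate | C#CC[C@@H](OC(=O)c1c(C)cc(OCOC)cc1OCOC)[C@@H](C)C(=O)CC(=O)CCC(=O)OC(C)(C)C | intermediate
13 | tert-butyl (7R,8R)-8-(ArCO2)-7-methyl-6-oxo-4-[(trimethylsilyl)oxy]undec-4-en-10-ynoate (not isolated; one O-silyl isomer drawn, alkene geometry undefined) | C#CC[C@@H](OC(=O)c1c(C)cc(OCOC)cc1OCOC)[C@@H](C)C(=O)C=C(O[Si](C)(C)C)CCC(=O)OC(C)(C)C | intermediate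
14 | tert-butyl (7R,8R)-8-(ArCO2)-5-(methoxymethyl)-7-methyl-4,6-dioxoundec-10-ynoate (C-5 epimers) | C#CC[C@@H](OC(=O)c1c(C)cc(OCOC)cc1OCOC)[C@@H](C)C(=O)C(COC)C(=O)CCC(=O)OC(C)(C)C | intermediate
15 | tert-butyl 3-[(3R,4R)-4-(ArCO2)-8-hydroxy-1-(methoxymethyl)-3-methyl-2-oxobicyclo[4.2.0]oct-6-en-8-yl]propanoate (not isolated; C-1 and C-8 as formed) | Cc1cc(OCOC)cc(OCOC)c1C(=O)O[C@@H]1CC2=CC(O)(CCC(=O)OC(C)(C)C)C2(COC)C(=O)[C@@H]1C | intermediate
16 | tert-butyl (5Z)-5-[(4R,5R)-5-(ArCO2)-2-(methoxymethyl)-4-methyl-3-oxocyclohexylidene]-4-oxopentanoate (not isolated) | Cc1cc(OCOC)cc(OCOC)c1C(=O)O[C@@H]1C/C(=C/C(=O)CCC(=O)OC(C)(C)C)C(COC)C(=O)[C@@H]1C | intermediate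
17 | tert-butyl 3-[(6R,7R)-6-(ArCO2)-7-methyl-8-oxo-5,6,7,8-tetrahydro-1H-isochromen-3-yl]propanoate (not isolated) | Cc1cc(OCOC)cc(OCOC)c1C(=O)O[C@@H]1CC2=C(COC(CCC(=O)OC(C)(C)C)=C2)C(=O)[C@@H]1C | intermediate
18 | 3-[(6R,7R)-6-[(2,4-dihydroxy-6-methylbenzoyl)oxy]-7-methyl-8-oxo-5,6,7,8-tetrahydro-1H-isochromen-3-yl]propanoic acid | Cc1cc(O)cc(O)c1C(=O)O[C@@H]1CC2=C(COC(CCC(=O)O)=C2)C(=O)[C@@H]1C | target

## Step count and risks

Total step count: 9. Longest linear sequence: 8 (steps 1, 2, 3, 4, 6, 7, 8, 9).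

**Step 9 (the new photochemical cascade).** The enol fraction of a 2-substituted diketone is modest, a terminal alkyne is a poorer partner than an alkene, and the keto form can divert light into hydrogen abstraction. The acid stage could also epimerise C-7 or expel orsellinic acid with aromatisation if left too long. The fallback sets out from 14 and uses known chemistry, the thermal rhenium-catalysed insertion of a terminal alkyne into the C–C bond of a 1,3-dicarbonyl compound, run intramolecularly ([ReBr(CO)3(thf)]2, 5 mol %, toluene, 80 °C). It gives the conjugated enone tert-butyl 5-[(4R,5R)-5-(ArCO2)-2-(methoxymethyl)-4-methyl-3-oxocyclohex-1-en-1-yl]-4-oxopentanoate F1, a tautomer of 16. The acid treatment of step 9 then closes F1 to 17, where the fallback comes back to the route, and carries it on to 18.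

**Step 8 (C-methoxymethylation).** A hard oxocarbenium electrophile may give the O-alkylated enol ether, a second alkylation, or loss of methanol to the 2-methylene diketone. The fallback sets out from 12 and swaps the ether for an amine leaving group. A Mannich reaction with N,N-dimethylmethyleneiminium chloride (CH2Cl2, rt; C-selective) gives tert-butyl (7R,8R)-8-(ArCO2)-5-[(dimethylamino)methyl]-7-methyl-4,6-dioxoundec-10-ynoate hydrochloride F2. Irradiation of this salt as in step 9 gives tert-butyl (5Z)-5-[(4R,5R)-5-(ArCO2)-2-[(dimethylamino)methyl]-4-methyl-3-oxocyclohexylidene]-4-oxopentanoate hydrochloride F3. Aqueous NaHCO3/CH2Cl2 then frees the amine, E1cB loss of dimethylamine gives the 1-oxatriene, and oxa-6π closure delivers 17, where the fallback comes back to the route; the acid part of step 9 finishes to 18.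

**Step 7 (crossed Claisen).** The α-branched Weinreb amide may acylate the ketone enolate slowly, and enolisation of 11 may not be fully methyl-selective. The fallback sets out from 10 and replaces acylation by aldol addition and oxidation. iBu2AlH (THF, −78 °C) gives the aldehyde (2R,3R)-2-methyl-1-oxohex-5-yn-3-yl 2,4-bis(methoxymethoxy)-6-methylbenzoate F4. The lithium enolate of 11 (LiN(iPr)2, THF, −78 °C) adds to it to give tert-butyl 8-(ArCO2)-6-hydroxy-7-methyl-4-oxoundec-10-ynoate F5 (C-7 and C-8 as in 10, C-6 epimers). Dess–Martin periodinane (NaHCO3, CH2Cl2) oxidises F5 to 12, where the fallback comes back to the route.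

## Further compounds

F1 | step 9 | tert-butyl 5-[(4R,5R)-5-(ArCO2)-2-(methoxymethyl)-4-methyl-3-oxocyclohex-1-en-1-yl]-4-oxopentanoate | Cc1cc(OCOC)cc(OCOC)c1C(=O)O[C@@H]1CC(CC(=O)CCC(=O)OC(C)(C)C)=C(COC)C(=O)[C@@H]1C
F2 | step 8 | tert-butyl (7R,8R)-8-(ArCO2)-5-[(dimethylamino)methyl]-7-methyl-4,6-dioxoundec-10-ynoate hydrochloride | C#CC[C@@H](OC(=O)c1c(C)cc(OCOC)cc1OCOC)[C@@H](C)C(=O)C(CN(C)C)C(=O)CCC(=O)OC(C)(C)C.Cl
F3 | step 8 | tert-butyl (5Z)-5-[(4R,5R)-5-(ArCO2)-2-[(dimethylamino)methyl]-4-methyl-3-oxocyclohexylidene]-4-oxopentanoate hydrochloride | Cc1cc(OCOC)cc(OCOC)c1C(=O)O[C@@H]1C/C(=C/C(=O)CCC(=O)OC(C)(C)C)C(CN(C)C)C(=O)[C@@H]1C.Cl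
F4 | step 7 | (2R,3R)-2-methyl-1-oxohex-5-yn-3-yl 2,4-bis(methoxymethoxy)-6-methylbenzoate | C#CC[C@@H](OC(=O)c1c(C)cc(OCOC)cc1OCOC)[C@@H](C)C=O
F5 | step 7 | tert-butyl 8-(ArCO2)-6-hydroxy-7-methyl-4-oxoundec-10-ynoate (C-7 and C-8 as in 10, C-6 epimers) | C#CC[C@@H](OC(=O)c1c(C)cc(OCOC)cc1OCOC)[C@@H](C)C(O)CC(=O)CCC(=O)OC(C)(C)C
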